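**Retrosynthetic overview**

- The chain is numbered C1 (benzylic carbon on ring A, the 4-hydroxy-3-methoxyphenyl) to C7 (benzylic carbon on ring B, the 3,4-dihydroxyphenyl). The strategy rests on the syn C3/C5 diol: C2–C7 is a 6-chloro-2,4,6-trideoxyhexose in open form, with C7 the aldehyde carbon, C5 and C3 the carbinols, C2 the chloromethyl carbon, and an oxane ring from the C3 oxygen to C7.
- Disconnections, last to first: the C7–O bond and the O-benzyl groups (hydrogenolysis), the acetates, C1–C2 (terminal epoxide plus ring A benzyl Grignard), C7–ring B (aryl Grignard plus lactol), then C3–C4 and C5–C6 (double aldol of acetaldehyde onto chloroacetaldehyde by 2-deoxy-D-ribose-5-phosphate aldolase, DERA).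
- Rings: the only ring built is the oxane lactol (step 1), opened again in step 2. A transient oxirane (step 3) is opened in step 5. Both arenes are bought.
- The diol is pseudo-meso, so the fixed sense of the enzyme is matched to the (3R,5S) target by putting ring B on the lactol carbon and the ring A benzyl unit on the chloromethyl carbon.

Key step: step 1

Remark: the C7 carbinol made in step 2 is not controlled and is carried as both epimers, because step 7 removes that oxygen; changes of CIP descriptor along the route reflect priority changes only, not inversion.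

**Route**

Step 1
Reactants: 1 acetaldehyde (2 equiv); 2 chloroacetaldehyde
Product: 5 (4R,6S)-6-(chloromethyl)oxane-2,4-diol [(3R,5S)-6-chloro-2,4,6-trideoxyhexopyranose], via (S)-4-chloro-3-hydroxybutanal 3 (not isolated), via open-chain (3R,5S)-6-chloro-3,5-dihydroxyhexanal 4 (not isolated)
Conditions: DERA (E. coli lysate), H2O, pH 7.2 buffer, 25 °C, slow co-feed of 1 (2.1 equiv) and 2 (commercial aq. solution); acetone, filter; EtOAc extraction
Reagents that add atoms: none
Why: Tandem enzymatic aldol addition, the closest known type being the sequential DERA-catalysed addition of two acetaldehyde units to an α-substituted acetaldehyde: the active-site lysine forms an enamine with 1 that adds to the carbonyl of 2 to give 3, and 3 is the acceptor for a second enamine, giving 4. The oxane ring closes by 6-exo-trig attack of the C3 hydroxyl on the C7 aldehyde carbon, and this hemiacetal formation withdraws 4 from the aldol equilibria so that no third unit is added. Both carbinol centres are set by the enzyme alone: the enamine attacks each acceptor from the same face, giving S at the chlorohydrin carbon and R at the second carbinol, which is the syn diol in one absolute sense; the anomeric centre is left as a mixture and is of no consequence. The step needs cross-selectivity (2 as first acceptor, 1 only as donor) over self-aldol of 1, which should be secured because 2 is the more electrophilic aldehyde and is not taken as a donor, and because slow feeding keeps both aldehyde concentrations low enough to spare the enzyme.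

Step 2
Reactants: 5 (4R,6S)-6-(chloromethyl)oxane-2,4-diol; 6 4-bromo-1,2-bis(benzyloxy)benzene
Product: 8 (1RS,3S,5S)-1-[3,4-bis(benzyloxy)phenyl]-6-chlorohexane-1,3,5-triol, via [3,4-bis(benzyloxy)phenyl]magnesium bromide 7 (not isolated)
Conditions: 6 (4 equiv), Mg, cat. I2, THF, 45 °C; then 5 in THF, 0 °C → rt; sat. aq. NH4Cl
Reagents that add atoms: none
Why: Grignard addition to a lactol: two equivalents of 7 deprotonate the hydroxyls, the magnesium lactolate opens to the aldehyde form (the dialkoxide of 4) and a third equivalent adds to C7, while the alkyl chloride is inert to an aryl Grignard at this temperature, C3 and C5 are untouched, and the new C7 carbinol forms as an epimer mixture that step 7 erases.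

Step 3
Reactants: 8 (1RS,3S,5S)-1-[3,4-bis(benzyloxy)phenyl]-6-chlorohexane-1,3,5-triol
Product: 9 (1RS,3S)-1-[3,4-bis(benzyloxy)phenyl]-4-[(2S)-oxiran-2-yl]butane-1,3-diol
Conditions: K2CO3 (2 equiv), MeOH, 0 °C → rt
Reagents that add atoms: none
Why: Chlorohydrin-to-epoxide closure (intramolecular Williamson etherification, 3-exo-tet): the C3 alkoxide displaces chloride at the primary carbon C2, so no bond to C3 is broken and its configuration is retained, and under mild carbonate base this closure should outrun attack by the more distant hydroxyls.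

Step 4
Reactants: 10 (4-benzyloxy-3-methoxyphenyl)methanol
Product: 11 1-(benzyloxy)-4-(chloromethyl)-2-methoxybenzene
Conditions: SOCl2 (1.2 equiv), cat. DMF, CH2Cl2, 0 °C → rt; evaporate, use crude
Reagents that add atoms: thionyl chloride, ClS(Cl)=O
Why: Deoxychlorination of an electron-rich benzylic alcohol through its chlorosulfite; the aryl benzyl and methyl ethers are stable to these conditions.

Step 5
Reactants: 9 (1RS,3S)-1-[3,4-bis(benzyloxy)phenyl]-4-[(2S)-oxiran-2-yl]butane-1,3-diol; 11 1-(benzyloxy)-4-(chloromethyl)-2-methoxybenzene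
Product: 13 (1RS,3R,5R)-1-[3,4-bis(benzyloxy)phenyl]-7-[4-(benzyloxy)-3-methoxyphenyl]heptane-1,3,5-triol, via [4-(benzyloxy)-3-methoxybenzyl]magnesium chloride 12 (not isolated)
Conditions: 11 (4.5 equiv), Mg, cat. I2, THF, 0 °C, slow addition at high dilution; then 9, CuI (10 mol %), THF, −40 → 0 °C; sat. aq. NH4Cl
Reagents that add atoms: none
Why: Copper-catalysed Grignard opening of a terminal epoxide: after two equivalents of 12 are spent on the hydroxyls, the benzyl nucleophile attacks the unsubstituted carbon C2 in an SN2 sense to form C1–C2, so the C3–O bond and its configuration are not touched.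

Step 6
Reactants: 13 (1RS,3R,5R)-1-[3,4-bis(benzyloxy)phenyl]-7-[4-(benzyloxy)-3-methoxyphenyl]heptane-1,3,5-triol
Product: 14 (1RS,3R,5R)-1-[3,4-bis(benzyloxy)phenyl]-7-[4-(benzyloxy)-3-methoxyphenyl]heptane-1,3,5-triyl triacetate
Conditions: Ac2O (6 equiv), pyridine, cat. DMAP, CH2Cl2, rt
Reagents that add atoms: acetic anhydride, CC(=O)OC(C)=O
Why: DMAP-catalysed acylation of three secondary alcohols by acyl transfer from acetic anhydride; no stereocentre is involved.

Step 7
Reactants: 14 (1RS,3R,5R)-1-[3,4-bis(benzyloxy)phenyl]-7-[4-(benzyloxy)-3-methoxyphenyl]heptane-1,3,5-triyl triacetate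
Product: 15 (3R,5S)-7-(3,4-dihydroxyphenyl)-1-(4-hydroxy-3-methoxyphenyl)heptane-3,5-diyl diacetate
Conditions: H2 (1–3 bar), 10% Pd/C, EtOAc/AcOH 10:1, rt; filtration under argon
Reagents that add atoms: none
Why: Heterogeneous catalytic hydrogenolysis: Pd/C cleaves the three O-benzyl ethers and the benzylic C7–OAc bond (activated by the para-oxygenated ring B, also by way of the quinone methide once the 4-hydroxyl is free), whereas the C3 and C5 acetates have no benzylic C–O bond and survive, so the C7 centre disappears and C3 and C5 are unchanged.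

**Compound list**

1 | acetaldehyde | CC=O | starting material
2 | chloroacetaldehyde | ClCC=O | starting material
3 | (S)-4-chloro-3-hydroxybutanal | O=CC[C@H](O)CCl | intermediate (not isolated)
4 | (3R,5S)-6-chloro-3,5-dihydroxyhexanal, open-chain form | O=CC[C@H](O)C[C@H](O)CCl | intermediate (not isolated)
5 | (4R,6S)-6-(chloromethyl)oxane-2,4-diol [(3R,5S)-6-chloro-2,4,6-trideoxyhexopyranose, both anomers] | OC1C[C@H](O)C[C@H](O1)CCl | intermediate
6 | 4-bromo-1,2-bis(benzyloxy)benzene | Brc1ccc(OCc2ccccc2)c(OCc2ccccc2)c1 | starting material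
7 | [3,4-bis(benzyloxy)phenyl]magnesium bromide | Br[Mg]c1ccc(OCc2ccccc2)c(OCc2ccccc2)c1 | intermediate (not isolated)
8 | (1RS,3S,5S)-1-[3,4-bis(benzyloxy)phenyl]-6-chlorohexane-1,3,5-triol (epimers at the aryl carbinol) | OC(c1ccc(OCc2ccccc2)c(OCc2ccccc2)c1)C[C@H](O)C[C@H](O)CCl | intermediate
9 | (1RS,3S)-1-[3,4-bis(benzyloxy)phenyl]-4-[(2S)-oxiran-2-yl]butane-1,3-diol | OC(c1ccc(OCc2ccccc2)c(OCc2ccccc2)c1)C[C@H](O)C[C@H]1CO1 | intermediate
10 | (4-benzyloxy-3-methoxyphenyl)methanol | OCc1ccc(OCc2ccccc2)c(OC)c1 | starting material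
11 | 1-(benzyloxy)-4-(chloromethyl)-2-methoxybenzene | ClCc1ccc(OCc2ccccc2)c(OC)c1 | intermediate
12 | [4-(benzyloxy)-3-methoxybenzyl]magnesium chloride | Cl[Mg]Cc1ccc(OCc2ccccc2)c(OC)c1 | intermediate (not isolated)
13 | (1RS,3R,5R)-1-[3,4-bis(benzyloxy)phenyl]-7-[4-(benzyloxy)-3-methoxyphenyl]heptane-1,3,5-triol | OC(c1ccc(OCc2ccccc2)c(OCc2ccccc2)c1)C[C@H](O)C[C@H](O)CCc1ccc(OCc2ccccc2)c(OC)c1 | intermediate
14 | (1RS,3R,5R)-1-[3,4-bis(benzyloxy)phenyl]-7-[4-(benzyloxy)-3-methoxyphenyl]heptane-1,3,5-triyl triacetate | CC(=O)OC(c1ccc(OCc2ccccc2)c(OCc2ccccc2)c1)C[C@H](OC(C)=O)C[C@H](OC(C)=O)CCc1ccc(OCc2ccccc2)c(OC)c1 | intermediate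
15 | (3R,5S)-7-(3,4-dihydroxyphenyl)-1-(4-hydroxy-3-methoxyphenyl)heptane-3,5-diyl diacetate (C1 on ring A) | COc1cc(CC[C@H](C[C@H](CCc2ccc(O)c(O)c2)OC(C)=O)OC(C)=O)ccc1O | target

**Step count**

Total: 7 steps. Longest linear sequence: 6 steps (1 → 2 → 3 → 5 → 6 → 7); step 4 is a one-step branch.

**Steps most likely to fail, with fallbacks**

Step 2. The magnesium dialkoxide of the lactol may aggregate or precipitate, so that the open aldehyde form is reached too slowly and addition stays incomplete. The electron-rich benzylic carbinol may also re-close onto the C3 hydroxyl if the work-up turns acidic. The fallback sets out from 5 and makes the aldehyde open-chain and fully protected before the aryl unit is added: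
- Ethanethiol with conc. HCl at 0 °C should open the lactol to (2S,4R)-1-chloro-6,6-bis(ethylsulfanyl)hexane-2,4-diol F1.
- TBSOTf and 2,6-lutidine in CH2Cl2 should give the bis(tert-butyldimethylsilyl) ether of the dithioacetal F2.
- I2 and NaHCO3 in aqueous acetone should release (3R,5S)-3,5-bis[(tert-butyldimethylsilyl)oxy]-6-chlorohexanal F3.
- Grignard reagent 7 (1.3 equiv, THF, −78 °C) should add to give (3S,5S)-1-[3,4-bis(benzyloxy)phenyl]-3,5-bis[(tert-butyldimethylsilyl)oxy]-6-chlorohexan-1-ol F4.
- TBAF in THF at 0 °C should remove both silyl groups, and the route is rejoined at 8. Any epoxide formed by fluoride-induced closure is converted along with 8 in step 3.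

Step 5. Forming the electron-rich benzyl Grignard may lose material to Wurtz homocoupling. On the unprotected diol, the C7 alkoxide may also open the epoxide intramolecularly (6-exo) faster than the cuprate does. The fallback sets out from 9 and 11 and replaces the Grignard by a sulfone-stabilised carbanion on a protected epoxide:
- Chloride 11 and PhSO2Na in DMF should give 1-(benzyloxy)-2-methoxy-4-[(phenylsulfonyl)methyl]benzene F5.
- Epoxide 9 with TESCl and imidazole in DMF should give its 1,3-bis-O-triethylsilyl ether F6.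
- The lithio derivative of F5 (n-BuLi, THF, −78 °C → rt) should open F6 at the terminal carbon to the γ-hydroxy sulfone 7-[3,4-bis(benzyloxy)phenyl]-1-[4-(benzyloxy)-3-methoxyphenyl]-1-(phenylsulfonyl)-5,7-bis(triethylsilyloxy)heptan-3-ol F7.
- Reductive desulfonylation with sodium amalgam and Na2HPO4 in MeOH/THF at −20 °C should give 7-[3,4-bis(benzyloxy)phenyl]-1-[4-(benzyloxy)-3-methoxyphenyl]-5,7-bis(triethylsilyloxy)heptan-3-ol F8.
- TBAF in THF should then return the route to 13.

Step 7. Cleavage of the benzylic C7–O bond may stall once the benzyl ethers are gone, or the quinone methide formed from the freed para-phenol may be captured by a nucleophile instead of being reduced. The fallback sets out from 14 and removes the C7 oxygen by ionic reduction before the hydrogenation: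
- Et3SiH and TFA in CH2Cl2 at −20 → 0 °C should ionise only the benzylic acetate and deliver hydride to C7, giving (3R,5S)-7-[3,4-bis(benzyloxy)phenyl]-1-[4-(benzyloxy)-3-methoxyphenyl]heptane-3,5-diyl diacetate F9.
- Hydrogenolysis of the three benzyl ethers (H2, 10% Pd/C, EtOAc) then has no C–O bond to cleave at C7, and the route is rejoined at 15. Any C6–C7 alkene formed by elimination would be saturated in that same hydrogenation.

**Further compounds**

F1 | step 2 | (2S,4R)-1-chloro-6,6-bis(ethylsulfanyl)hexane-2,4-diol | CCSC(SCC)C[C@H](O)C[C@H](O)CCl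
F2 | step 2 | (2S,4R)-2,4-bis[(tert-butyldimethylsilyl)oxy]-1-chloro-6,6-bis(ethylsulfanyl)hexane | CCSC(SCC)C[C@H](O[Si](C)(C)C(C)(C)C)C[C@H](O[Si](C)(C)C(C)(C)C)CCl
F3 | step 2 | (3R,5S)-3,5-bis[(tert-butyldimethylsilyl)oxy]-6-chlorohexanal | O=CC[C@H](O[Si](C)(C)C(C)(C)C)C[C@H](O[Si](C)(C)C(C)(C)C)CCl
F4 | step 2 | (3S,5S)-1-[3,4-bis(benzyloxy)phenyl]-3,5-bis[(tert-butyldimethylsilyl)oxy]-6-chlorohexan-1-ol (epimers at C1) | OC(c1ccc(OCc2ccccc2)c(OCc2ccccc2)c1)C[C@H](O[Si](C)(C)C(C)(C)C)C[C@H](O[Si](C)(C)C(C)(C)C)CCl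
F5 | step 5 | 1-(benzyloxy)-2-methoxy-4-[(phenylsulfonyl)methyl]benzene | COc1cc(CS(=O)(=O)c2ccccc2)ccc1OCc1ccccc1
F6 | step 5 | 1,3-bis-O-triethylsilyl ether of epoxy diol 9 | CC[Si](CC)(CC)OC(c1ccc(OCc2ccccc2)c(OCc2ccccc2)c1)C[C@H](O[Si](CC)(CC)CC)C[C@H]1CO1
F7 | step 5 | 7-[3,4-bis(benzyloxy)phenyl]-1-[4-(benzyloxy)-3-methoxyphenyl]-1-(phenylsulfonyl)-5,7-bis(triethylsilyloxy)heptan-3-ol (target numbering; epimers at C1 and C7) | CC[Si](CC)(CC)OC(c1ccc(OCc2ccccc2)c(OCc2ccccc2)c1)C[C@H](O[Si](CC)(CC)CC)C[C@H](O)CC(c1ccc(OCc2ccccc2)c(OC)c1)S(=O)(=O)c1ccccc1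
F8 | step 5 | 7-[3,4-bis(benzyloxy)phenyl]-1-[4-(benzyloxy)-3-methoxyphenyl]-5,7-bis(triethylsilyloxy)heptan-3-ol (target numbering; epimers at C7) | CC[Si](CC)(CC)OC(c1ccc(OCc2ccccc2)c(OCc2ccccc2)c1)C[C@H](O[Si](CC)(CC)CC)C[C@H](O)CCc1ccc(OCc2ccccc2)c(OC)c1
F9 | step 7 | (3R,5S)-7-[3,4-bis(benzyloxy)phenyl]-1-[4-(benzyloxy)-3-methoxyphenyl]heptane-3,5-diyl diacetate (target numbering) | C(c1ccc(OCc2ccccc2)c(OCc2ccccc2)c1)C[C@H](OC(C)=O)C[C@H](OC(C)=O)CCc1ccc(OCc2ccccc2)c(OC)c1
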